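## Analysis of the target

The target 22 is a flavone: benzene ring A (C4a, C5, C6, C7, C8, C8a) is fused to a 4-pyranone (ring C: O1, C2, C3, C4) that carries the phenyl ring B at C2. Ring A is fully differentiated, with OMe at C5, H at C6, OH at C7 and, at C8, the C2' carbon of an N-methylpiperidine. C2' is the only stereocentre and is (R), so the stereochemical problem is one of absolute configuration alone. C2' is a benzylic amine carbon with two ortho oxygens (C7–OH and O1) and a para oxygen (C5–OMe). It can therefore lose its configuration by C2'–N heterolysis in strong acid, or by phenol-assisted opening of the piperidine at high temperature, and this is most likely before the electron-withdrawing pyranone is in place. The tertiary amine, the free phenol and the reducible C2=C3 enone are the other sensitive groups. The difficulty is to attach a configurationally defined sp3 carbon to the most hindered position of a penta-substituted, electron-rich benzene. The strategy rests on ring A being a phloroglucinol-type ring whose C8 bears C2': C8 can be the former carboxyl carbon of (R)-pipecolic acid (used as its N-Boc derivative 1), and the other five ring carbons can be grown onto it from open-chain pieces. Once the C8a oxygen is free, the C7 and C8a hydroxyls are exchanged by rotation about C8–C2', so C4a and C6 are equivalent and the pyranone needs no regiocontrol.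

## Retrosynthetic reasoning

**Pyranone (22 to 19 and 20).** The bonds C4a–C4, C3–C4 and O1–C2 are cut. C2, C3 and ring B come from alkyne 20, C4 from a one-carbon carbonyl insertion, and ring A is the aryl iodide 19. The pyranone is made last because it deactivates ring A and because its formation can be run near 40 °C in a basic medium, where C2' has no route to racemisation. A one-step thermal condensation of 18 with a β-keto ester would need more than 200 °C on a free ortho-aminoalkyl phenol and is set aside for that reason, as is any strongly acidic C-acylation. The forward reaction has to give ynone 21 and close it 6-endo onto the ortho hydroxyl.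

**Iodide (19 to 18).** The C4a–I bond is cut. In 18 the two free ring positions are equivalent and each is ortho or para to three oxygens, so one mild electrophilic iodination is enough and no regiochemical question arises.

**Nitrogen and oxygen adjustments (18 to 17 to 16).** Hydrogenolysis of the benzyl ether uncovers the second hydroxyl. Hydride reduction of the carbamate turns the Boc carbonyl carbon into the N-methyl carbon, so no separate deprotection and alkylation is needed. The hydride step is placed here, before any ketone or enone exists in the molecule.

**Ring A (16 to 9 and 11).** The bonds C6–C7, C4a–C5 and C7–C8 are cut, which opens ring A into α-diazo enone 9 and alkyne 11. This places every ring A substituent on one of two simple partners: C8 with its piperidine, C8a with its benzyloxy group and C4a come from 9; C5 with its methoxy group and C6 come from 11; C7 with its hydroxyl is the former carbonyl carbon of 9. C2' is then never formed or broken; it is carried through as an allylic, non-enolisable spectator. The forward reaction has to turn 9 into vinylketene 12, add 11 with the right orientation and aromatise.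

**Diazo enone (9 to 7).** The diazo carbon of 9 is the methyl carbon of ketone 7, so the C=N2 unit is installed by deacylative diazo transfer. Acylation of a diazoalkane with the corresponding enoyl chloride is avoided because the conjugated alkene would compete as a dipolarophile.

**Enone (7 to 3 and 6).** The C=C bond is cut to aldehyde 3 and keto phosphonate 6. One olefination then delivers the methyl ketone, the enol ether oxygen and the Z geometry together.

**Small pieces.** Aldehyde 3 comes from acid 1 by way of amide 2, which stops hydride reduction at the aldehyde stage. Phosphonate 6 comes from diazo phosphonate 4 and alcohol 5 by O–H insertion. Alkyne 11 comes from chloro acetal 10 by double elimination.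

## Alternatives that were turned down

**Alternative 1: N-acyliminium ion and vinylsilane on an intact ring A.**
- Disconnection: N–C2' and C2'–C3' of the piperidine.
- Forward key step: aldehyde carbamate A2, under a chiral Brønsted acid, would condense to the benzoxazinone-type N-acyliminium ion A3. Its Z-vinylsilane would attack through the silicon-bearing carbon and give tricyclic carbamate A1.
- For it: ring A is bought rather than built. The carbamate carbonyl serves as tether, as phenol protection and, after hydride reduction, as the N-methyl carbon. After alkene hydrogenation the route would reach an aminophenol of the same kind as 17 in a comparable number of steps.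
- Against it: C2' must be set by a chiral counter-anion acting on a flat cation that three ring oxygens stabilise. Such a long-lived, loosely paired cation transmits little of the anion's chirality. The vinylsilane is a modest nucleophile, so a strong acid is needed, and the same acid can re-ionise the doubly activated C2'–N bond of A1 and erode the selectivity.
- Comparison: this alternative is more convergent and needs no photochemistry and no volatile alkyne; on those points it is the stronger plan. The chosen strategy offers instead an enantiomeric purity that depends on no selective step.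

**Alternative 2: pyridine ring by cobalt-mediated cocyclisation.**
- Disconnection: C2'–C3', C4'–C5' and N–C6'.
- Forward key step: nitrile A5, two molecules of ethyne A6 and (C5H5)Co(CO)2 A7 (a complex of monovalent cobalt) would give aryl pyridine A4.
- For it: it is the shortest assembly of the carbon–nitrogen skeleton, from the cheapest alkyne, with no regiochemical issue.
- Against it: A4 is flat, so C2' would have to be created later by N-methylation and enantioselective hydrogenation of a pyridinium salt whose aryl group has two ortho substituents. That is a hindered and poorly predictable substrate. The two ortho acetal ethers of A5 also slow nitrile coordination, so alkyne trimerisation would compete. Their later removal needs acid on the most ionisable form of the benzylic amine.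
- Comparison: step economy favours this alternative. The chosen strategy has the (R) configuration secured from its first compound.

**Alternative 3: sulfinyl imine and a bifunctional Grignard reagent.**
- Disconnection: C2'–C3' and N–C6', with C2' made by addition to a C=N bond on an intact ring A.
- Forward key step: Grignard reagent A10 would add to sulfinyl aldimine A9, and the resulting sulfinamide anion would displace chloride to give piperidine A8.
- For it: the reaction type is well established and auxiliary-controlled, it forms two bonds and the ring in one flask, and diastereomers can be separated to upgrade purity. It is probably the shortest route to an 8-piperidinyl ring A and is stronger than the chosen plan on precedent and step count.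
- Against it: the imine carbon of A9 is shielded by two ortho acetal ethers and deactivated by three donors. These ethers can chelate magnesium and switch the addition between chelated and open transition states, so the sense and level of induction at C2' are uncertain for this substrate. Removal of the sulfinyl and acetal groups needs acid on the free, electron-rich benzylic amine, and N-methylation is a separate step.
- Comparison: the chosen strategy avoids any diastereoselective addition and any acid deprotection at C2'. It pays with a photochemical step and a volatile reagent.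

Key step: step 7

Remark on the chemistry: rotation about the C8–C2' bond of 18 is taken to be fast, so its two hydroxyls and its two ring CH positions are equivalent. Ring A atoms carry flavone numbers from step 7 on, and C2' is the piperidine carbon on C8.

## Route

Step 1
Reactants: 1 (R)-1-(tert-butoxycarbonyl)piperidine-2-carboxylic acid
Product: 2 tert-butyl (R)-2-[methoxy(methyl)carbamoyl]piperidine-1-carboxylate
Conditions: CDI, CH2Cl2, 0 °C to rt; then MeNH(OMe)·HCl, rt
Reagents that add atoms: N,O-dimethylhydroxylamine hydrochloride, CNOC.Cl
Why: Amide coupling through the acyl imidazole (Weinreb amide formation); a urethane-protected α-amino acid is activated this way without oxazolone formation, so C2' should keep its configuration.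

Step 2
Reactants: 2 tert-butyl (R)-2-[methoxy(methyl)carbamoyl]piperidine-1-carboxylate
Product: 3 tert-butyl (R)-2-formylpiperidine-1-carboxylate
Conditions: LiAlH4, THF, –20 °C; then aq. potassium sodium tartrate, 0 °C
Reagents that add atoms: none
Why: Hydride reduction of a Weinreb amide stops at the chelated tetrahedral intermediate, which releases the aldehyde only on work-up; 3 is configurationally labile and is used at once without chromatography.

Step 3
Reactants: 4 dimethyl (1-diazo-2-oxopropyl)phosphonate; 5 benzyl alcohol
Product: 6 dimethyl [1-(benzyloxy)-2-oxopropyl]phosphonate (racemic)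
Conditions: Rh2(OAc)4 (1 mol%), toluene, 80 °C
Reagents that add atoms: none
Why: Rhodium carbenoid O–H insertion; the carbenoid from the diazo phosphonate is captured by the alcohol oxygen and a 1,2-proton shift gives the α-alkoxy β-keto phosphonate, whose stereocentre is lost in step 4.

Step 4
Reactants: 3 tert-butyl (R)-2-formylpiperidine-1-carboxylate; 6 dimethyl [1-(benzyloxy)-2-oxopropyl]phosphonate
Product: 7 tert-butyl (R)-2-[(Z)-2-(benzyloxy)-3-oxobut-1-en-1-yl]piperidine-1-carboxylate
Conditions: Ba(OH)2·8H2O, THF/H2O (40:1), 0 °C to rt
Reagents that add atoms: none
Why: Horner–Wadsworth–Emmons olefination; reversible addition of the keto phosphonate anion should place C2' trans to the acetyl group, which is the Z isomer because the benzyloxy oxygen has priority, and the mild heterogeneous base is of the kind that spares α-amino aldehydes from epimerisation; the Z isomer is purified by chromatography.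

Step 5
Reactants: 7 tert-butyl (R)-2-[(Z)-2-(benzyloxy)-3-oxobut-1-en-1-yl]piperidine-1-carboxylate
Product: 9 tert-butyl (R)-2-[(Z)-2-(benzyloxy)-4-diazo-3-oxobut-1-en-1-yl]piperidine-1-carboxylate, via trifluoroacetyl diketone 8 (not isolated)
Conditions: LiN(SiMe3)2, THF, –78 °C; CF3CO2CH2CF3, –78 °C; cold aq. HCl work-up; then MsN3, Et3N, H2O, MeCN, rt
Reagents that add atoms: 2,2,2-trifluoroethyl trifluoroacetate, O=C(OCC(F)(F)F)C(F)(F)F; methanesulfonyl azide, CS(=O)(=O)N=[N+]=[N-]
Why: Detrifluoroacetylative diazo transfer (a deacylative Regitz transfer); kinetic deprotonation occurs at the methyl group and not at C2', the trifluoroacetyl group activates that carbon for transfer and leaves on the sulfonamide nitrogen, and the conjugated alkene never meets a diazoalkane.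

Step 6
Reactants: 10 2-chloro-1,1-dimethoxyethane
Product: 11 methoxyethyne
Conditions: NaNH2 (3 equiv), liq. NH3, –33 °C; then NH4Cl; distilled into cold ClCH2CH2Cl
Reagents that add atoms: none
Why: Double β-elimination; loss of methanol gives the chloro enol ether and loss of HCl gives the alkyne, held as its sodium acetylide until protonation; the product boils near room temperature and is kept as a cold stock solution.

Step 7
Reactants: 9 tert-butyl (R)-2-[(Z)-2-(benzyloxy)-4-diazo-3-oxobut-1-en-1-yl]piperidine-1-carboxylate; 11 methoxyethyne
Product: 16 tert-butyl (R)-2-[2-(benzyloxy)-6-hydroxy-4-methoxyphenyl]piperidine-1-carboxylate, via vinylketene 12 (not isolated), via cyclobutenone 13 (not isolated), via dienylketene 14 (not isolated), via cyclohexadienone 15 (not isolated)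
Conditions: 11 (4 equiv), ClCH2CH2Cl, hν (300 nm), 15 °C, sealed vessel; excess 11 purged; then 80 °C
Reagents that add atoms: none
Why: This is the photochemical Wolff variant of the Danheiser benzannulation, a known reaction of α-diazo enones with alkoxyalkynes. Light expels N2 from 9 and the alkenyl group migrates, giving vinylketene 12 with the Z enol ether intact. The ketene carbonyl carbon (future C7) is attacked by the unsubstituted, nucleophilic carbon of 11 (C6) and the ketene α-carbon (C4a) bonds to the methoxy-bearing carbon (C5); the polarisation of the alkynyl ether fixes this orientation, so 13 is the 3-methoxy-4-alkenylcyclobutenone and the methoxy group ends meta to the new hydroxyl and para to C8. Four-electron conrotatory opening of 13, by light or at 80 °C, is reversible and gives dienylketene 14; only the isomer with the alkenyl group turned inward can react further. Ring A then closes by thermal six-electron disrotatory electrocyclisation of 14 (C7–C8 bond) to 15, which tautomerises irreversibly to phenol 16. No stereocentre is created, since the sp3 carbons of 13 and 15 vanish on aromatisation, and C2' is a spectator that is neither enolisable nor conjugated to the ketene. The Z geometry of 9 holds the C2'–H bond away from the ketene carbon, which closes off a 1,5-hydrogen shift, and turns the piperidine outward in the electrocyclisation. The step needs [2+2] addition to outrun ketene dimerisation, which the excess of the electron-rich alkyne should secure.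

Step 8
Reactants: 16 tert-butyl (R)-2-[2-(benzyloxy)-6-hydroxy-4-methoxyphenyl]piperidine-1-carboxylate
Product: 17 (R)-3-(benzyloxy)-5-methoxy-2-(1-methylpiperidin-2-yl)phenol
Conditions: LiAlH4 (excess), THF, reflux; then aq. potassium sodium tartrate
Reagents that add atoms: none
Why: Hydride reduction of a carbamate to an N-methyl amine by way of the formamide and the iminium ion; the phenol is only deprotonated, the ethers are inert, and the aprotic basic medium offers no route to C2'–N cleavage.

Step 9
Reactants: 17 (R)-3-(benzyloxy)-5-methoxy-2-(1-methylpiperidin-2-yl)phenol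
Product: 18 (R)-5-methoxy-2-(1-methylpiperidin-2-yl)benzene-1,3-diol
Conditions: H2 (1 atm), 10% Pd/C, AcOH (1.1 equiv), MeOH, rt
Reagents that add atoms: none
Why: Hydrogenolysis of an aryl benzyl ether; the acid keeps the amine protonated so that it does not poison the catalyst, and the ring C2'–N bond, shielded by two ortho substituents, should be cleaved much more slowly; 18 is air-sensitive and is carried on as its acetate salt.

Step 10
Reactants: 18 (R)-5-methoxy-2-(1-methylpiperidin-2-yl)benzene-1,3-diol
Product: 19 (R)-4-iodo-5-methoxy-2-(1-methylpiperidin-2-yl)benzene-1,3-diol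
Conditions: NIS (1.0 equiv), MeCN, –30 to 0 °C
Reagents that add atoms: N-iodosuccinimide, O=C1CCC(=O)N1I
Why: Electrophilic aromatic iodination; the two free ring positions are equivalent and each is activated by three oxygens, one equivalent at low temperature limits di-iodination, and the ammonium form keeps the nitrogen away from the iodinating agent.

Step 11
Reactants: 19 (R)-4-iodo-5-methoxy-2-(1-methylpiperidin-2-yl)benzene-1,3-diol; 20 phenylacetylene
Product: 22 (R)-7-hydroxy-5-methoxy-8-(1-methylpiperidin-2-yl)-2-phenyl-4H-chromen-4-one, via ynone 21 (not isolated)
Conditions: CO (1 atm), PdCl2(PPh3)2 (5 mol%), Ph2P(CH2)3PPh2 (5 mol%), Et2NH, DMF, 40 °C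
Reagents that add atoms: carbon monoxide, [C-]#[O+]
Why: Carbonylative Sonogashira coupling and cyclisation of an ortho-iodophenol; oxidative addition to zerovalent palladium formed in the flask, CO insertion (fast for an electron-rich aryl group) and alkynylation give ynone 21, and Et2NH adds to 21 so that the ortho hydroxyl closes 6-endo to the flavone and not 5-exo to an aurone; at 40 °C in a basic medium C2' has no route to racemisation.

## Compound list

1 | (R)-1-(tert-butoxycarbonyl)piperidine-2-carboxylic acid | OC(=O)[C@H]1CCCCN1C(=O)OC(C)(C)C | starting material
2 | tert-butyl (R)-2-[methoxy(methyl)carbamoyl]piperidine-1-carboxylate | CON(C)C(=O)[C@H]1CCCCN1C(=O)OC(C)(C)C | intermediate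
3 | tert-butyl (R)-2-formylpiperidine-1-carboxylate | O=C[C@H]1CCCCN1C(=O)OC(C)(C)C | intermediate
4 | dimethyl (1-diazo-2-oxopropyl)phosphonate | COP(=O)(OC)C(=[N+]=[N-])C(C)=O | starting material
5 | benzyl alcohol | OCc1ccccc1 | starting material
6 | dimethyl [1-(benzyloxy)-2-oxopropyl]phosphonate (racemic) | COP(=O)(OC)C(OCc1ccccc1)C(C)=O | intermediate
7 | tert-butyl (R)-2-[(Z)-2-(benzyloxy)-3-oxobut-1-en-1-yl]piperidine-1-carboxylate | CC(=O)/C(OCc1ccccc1)=C/[C@H]1CCCCN1C(=O)OC(C)(C)C | intermediate
8 | tert-butyl (R)-2-[(Z)-2-(benzyloxy)-6,6,6-trifluoro-3,5-dioxohex-1-en-1-yl]piperidine-1-carboxylate | O=C(CC(=O)/C(OCc1ccccc1)=C/[C@H]1CCCCN1C(=O)OC(C)(C)C)C(F)(F)F | intermediate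
9 | tert-butyl (R)-2-[(Z)-2-(benzyloxy)-4-diazo-3-oxobut-1-en-1-yl]piperidine-1-carboxylate | [N-]=[N+]=CC(=O)/C(OCc1ccccc1)=C/[C@H]1CCCCN1C(=O)OC(C)(C)C | intermediate
10 | 2-chloro-1,1-dimethoxyethane (chloroacetaldehyde dimethyl acetal) | COC(CCl)OC | starting material
11 | methoxyethyne (methoxyacetylene) | COC#C | intermediate
12 | tert-butyl (R)-2-[(Z)-2-(benzyloxy)-4-oxobuta-1,3-dien-1-yl]piperidine-1-carboxylate (vinylketene) | O=C=C/C(OCc1ccccc1)=C/[C@H]1CCCCN1C(=O)OC(C)(C)C | intermediate
13 | tert-butyl (2R)-2-[(Z)-2-(benzyloxy)-2-(2-methoxy-4-oxocyclobut-2-en-1-yl)ethenyl]piperidine-1-carboxylate (both epimers at the ring carbon) | COC1=CC(=O)C1/C(OCc1ccccc1)=C/[C@H]1CCCCN1C(=O)OC(C)(C)C | intermediate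
14 | tert-butyl (R)-2-[(1Z,3E)-2-(benzyloxy)-4-methoxy-6-oxohexa-1,3,5-trien-1-yl]piperidine-1-carboxylate (dienylketene) | O=C=C/C(OC)=C\C(OCc1ccccc1)=C\[C@H]1CCCCN1C(=O)OC(C)(C)C | intermediate
15 | tert-butyl (2R)-2-[2-(benzyloxy)-4-methoxy-6-oxocyclohexa-2,4-dien-1-yl]piperidine-1-carboxylate (both epimers at the ring carbon) | COC1=CC(=O)C([C@H]2CCCCN2C(=O)OC(C)(C)C)C(OCc2ccccc2)=C1 | intermediate
16 | tert-butyl (R)-2-[2-(benzyloxy)-6-hydroxy-4-methoxyphenyl]piperidine-1-carboxylate | COc1cc(O)c([C@H]2CCCCN2C(=O)OC(C)(C)C)c(OCc2ccccc2)c1 | intermediate
17 | (R)-3-(benzyloxy)-5-methoxy-2-(1-methylpiperidin-2-yl)phenol | COc1cc(O)c([C@H]2CCCCN2C)c(OCc2ccccc2)c1 | intermediate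
18 | (R)-5-methoxy-2-(1-methylpiperidin-2-yl)benzene-1,3-diol | COc1cc(O)c([C@H]2CCCCN2C)c(O)c1 | intermediate
19 | (R)-4-iodo-5-methoxy-2-(1-methylpiperidin-2-yl)benzene-1,3-diol | COc1cc(O)c([C@H]2CCCCN2C)c(O)c1I | intermediate
20 | phenylacetylene | C#Cc1ccccc1 | starting material
21 | (R)-1-[2,4-dihydroxy-6-methoxy-3-(1-methylpiperidin-2-yl)phenyl]-3-phenylprop-2-yn-1-one | COc1cc(O)c([C@H]2CCCCN2C)c(O)c1C(=O)C#Cc1ccccc1 | intermediate
22 | (R)-7-hydroxy-5-methoxy-8-(1-methylpiperidin-2-yl)-2-phenyl-4H-chromen-4-one | COc1cc(O)c([C@H]2CCCCN2C)c2oc(-c3ccccc3)cc(=O)c12 | target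

## Step count and least certain steps

Total: 11 steps. Longest linear sequence: 9 steps (1 to 22 through steps 1, 2, 4, 5, 7, 8, 9, 10 and 11). Steps 3 and 6 are one-step side branches.

**Step 7 (key step).** The most likely failure is incomplete capture of vinylketene 12, because the alkyne is volatile and is also consumed by side reactions. Ketene dimerisation, acylation of the product phenol by the ketene, or photochemical Z-to-E isomerisation followed by a 1,5-hydrogen shift from C2' would then take over. Fallback, from 10 and 9 back to 16: the sodium acetylide formed from 10 as in step 6 would be silylated with Me3SiCl before protonation, giving 1-methoxy-2-(trimethylsilyl)ethyne F1, a distillable liquid that can be used in large excess in an open photoreactor. Irradiation of 9 with F1 and heating as in step 7 should give tert-butyl (R)-2-[2-(benzyloxy)-6-hydroxy-4-methoxy-5-(trimethylsilyl)phenyl]piperidine-1-carboxylate F2 with the same orientation (silicon on C6). Ipso-protodesilylation of this very electron-rich aryl silane with pyridinium p-toluenesulfonate in MeOH would return to 16.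

**Step 11.** Oxidative addition of the electron-rich, doubly ortho-substituted iodide may be slow, and direct coupling without CO insertion followed by 5-endo closure would lead to a benzofuran. Fallback, from 18 to 22 without 19: C-acetylation with Ac2O and BF3·OEt2 at rt, then K2CO3 in MeOH to cleave O-acetates, would give 1-[2,4-dihydroxy-6-methoxy-3-[(R)-1-methylpiperidin-2-yl]phenyl]ethanone F3. Its trianion, from LiN(SiMe3)2 (4.5 equiv) in THF at –78 °C, would be C-benzoylated with PhCOCl (a Baker–Venkataraman-type acylation) to give 1-[2,4-dihydroxy-6-methoxy-3-[(R)-1-methylpiperidin-2-yl]phenyl]-3-phenylpropane-1,3-dione F4. Cyclodehydration in AcOH with a little H2SO4 at 50 °C would give 22. This sequence exposes the benzylic amine to acid, so the enantiomeric purity would have to be checked after each stage.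

**Step 4.** The tetrasubstituted phosphonate carbanion may add slowly to the α-branched aldehyde, which would give time for epimerisation of 3 and could leave the alkene geometry poorly controlled. Fallback, from 3 to 7: aldol addition of the lithium enolate of methyl 2-(benzyloxy)acetate (LiN(i-Pr)2, THF, –78 °C) would give methyl 2-(benzyloxy)-3-[(R)-1-(tert-butoxycarbonyl)piperidin-2-yl]-3-hydroxypropanoate F5 as a mixture of diastereomers. Mesylation (MsCl, Et3N) and E1cB elimination with DBU at 0 °C would give methyl (Z)-2-(benzyloxy)-3-[(R)-1-(tert-butoxycarbonyl)piperidin-2-yl]prop-2-enoate F6. MeNH(OMe)·HCl with i-PrMgCl at –20 °C would give tert-butyl (R)-2-[(Z)-2-(benzyloxy)-3-[methoxy(methyl)amino]-3-oxoprop-1-en-1-yl]piperidine-1-carboxylate F7, and MeMgBr at 0 °C would give 7.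

**Step 9.** Once the amine is protonated, hydrogenolysis of the benzylic C2'–N bond (ring opening of the piperidine) may compete with cleavage of the benzyl ether. Fallback, from 16 to 18 with the order of steps 8 and 9 reversed: hydrogenolysis of 16 itself (H2, 10% Pd/C, EtOAc, rt), where the nitrogen is a non-basic carbamate, would give tert-butyl (R)-2-(2,6-dihydroxy-4-methoxyphenyl)piperidine-1-carboxylate F8. LiAlH4 in refluxing THF would then give 18.

## Further compounds

F1 | step 7 | 1-methoxy-2-(trimethylsilyl)ethyne | COC#C[Si](C)(C)C
F2 | step 7 | tert-butyl (R)-2-[2-(benzyloxy)-6-hydroxy-4-methoxy-5-(trimethylsilyl)phenyl]piperidine-1-carboxylate | COc1cc(OCc2ccccc2)c([C@H]2CCCCN2C(=O)OC(C)(C)C)c(O)c1[Si](C)(C)C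
F3 | step 11 | 1-[2,4-dihydroxy-6-methoxy-3-[(R)-1-methylpiperidin-2-yl]phenyl]ethanone | COc1cc(O)c([C@H]2CCCCN2C)c(O)c1C(C)=O
F4 | step 11 | 1-[2,4-dihydroxy-6-methoxy-3-[(R)-1-methylpiperidin-2-yl]phenyl]-3-phenylpropane-1,3-dione | COc1cc(O)c([C@H]2CCCCN2C)c(O)c1C(=O)CC(=O)c1ccccc1
F5 | step 4 | methyl 2-(benzyloxy)-3-[(R)-1-(tert-butoxycarbonyl)piperidin-2-yl]-3-hydroxypropanoate (mixture of diastereomers) | COC(=O)C(OCc1ccccc1)C(O)[C@H]1CCCCN1C(=O)OC(C)(C)C
F6 | step 4 | methyl (Z)-2-(benzyloxy)-3-[(R)-1-(tert-butoxycarbonyl)piperidin-2-yl]prop-2-enoate | COC(=O)/C(OCc1ccccc1)=C/[C@H]1CCCCN1C(=O)OC(C)(C)C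
F7 | step 4 | tert-butyl (R)-2-[(Z)-2-(benzyloxy)-3-[methoxy(methyl)amino]-3-oxoprop-1-en-1-yl]piperidine-1-carboxylate | CON(C)C(=O)/C(OCc1ccccc1)=C/[C@H]1CCCCN1C(=O)OC(C)(C)C
F8 | step 9 | tert-butyl (R)-2-(2,6-dihydroxy-4-methoxyphenyl)piperidine-1-carboxylate | COc1cc(O)c([C@H]2CCCCN2C(=O)OC(C)(C)C)c(O)c1
A1 | alternative 1 | (R)-tricyclic aryl carbamate (benzoxazinone fused to a tetrahydropyridine with a C3'=C4' alkene) | COc1cc(OCc2ccccc2)c2c(c1)OC(=O)N1CCC=C[C@H]21
A2 | alternative 1 | 3-(benzyloxy)-2-formyl-5-methoxyphenyl N-[(Z)-4-(trimethylsilyl)but-3-en-1-yl]carbamate | COc1cc(OCc2ccccc2)c(C=O)c(OC(=O)NCC/C=C\[Si](C)(C)C)c1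
A3 | alternative 1 | 5-(benzyloxy)-7-methoxy-2-oxo-3-[(Z)-4-(trimethylsilyl)but-3-en-1-yl]-2H-1,3-benzoxazin-3-ium (N-acyliminium ion) | COc1cc(OCc2ccccc2)c2C=[N+](CC/C=C\[Si](C)(C)C)C(=O)Oc2c1
A4 | alternative 2 | 2-[4-methoxy-2,6-bis(methoxymethoxy)phenyl]pyridine | COCOc1cc(OC)cc(OCOC)c1-c1ccccn1
A5 | alternative 2 | 4-methoxy-2,6-bis(methoxymethoxy)benzonitrile | COCOc1cc(OC)cc(OCOC)c1C#N
A6 | alternative 2 | ethyne | C#C
A7 | alternative 2 | (C5H5)Co(CO)2, dicarbonyl(cyclopentadienyl)cobalt | [Co+].[CH-]1C=CC=C1.[C-]#[O+].[C-]#[O+]
A8 | alternative 3 | (R)-1-[(S)-tert-butylsulfinyl]-2-[4-methoxy-2,6-bis(methoxymethoxy)phenyl]piperidine | COCOc1cc(OC)cc(OCOC)c1[C@H]1CCCCN1[S@@](=O)C(C)(C)C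
A9 | alternative 3 | (S,E)-N-[4-methoxy-2,6-bis(methoxymethoxy)benzylidene]-2-methylpropane-2-sulfinamide | COCOc1cc(OC)cc(OCOC)c1/C=N/[S@@](=O)C(C)(C)C
A10 | alternative 3 | 4-chlorobutylmagnesium bromide | ClCCCC[Mg]Br
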